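The earlier runs and the new flask come from a simulation on assumed constants; scatter was added.

Take c_D and c_J from the same sample and watch their ratio, not either amount.

| flask | D | temperature | remark | time |
|---|---|---|---|---|
| Sunday's | 0.12 M | −10 °C | run made earlier |  |
| noon | 0.11 M |  | at −10 °C until 6.0 h, from then on at 30 °C | 20 h |
| spring | 0.15 M |  | at −10 °C throughout | 20 h |

- Sunday's (time / h: J / %, D / %): 0.667: 24.3, 67.3; 2.00: 32.3, 44.0; 3.00: 30.4, 36.4; 5.00: 24.9, 34.2; 8.00: 22.1, 27.4

(readings scatter by 1 percentage point)

- which of the two ends with the higher amount of J, in percent of the D charged ("neither" if they lie within 2 percentage points) (noon / spring / neither)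
- J at the end, in percent of the D charged, noon
- J at the end, in percent of the D charged, spring

- the earlier runs do not show what temperature does; that part of a forecast is a guess

Sunday's run was what I had. J read highest near 32.3 % at 2.00 h, and after that D and J fell together. Dividing the fall of D by the fall of J from 3.00 h to 8.00 h takes time out of the reckoning and gave 1.08, a rough figure, since each fall carries the scatter twice.

My rule of thumb followed: at −10 °C, once the two fall in step, c_D/c_J stands still, as in a pre-equilibrium. I took the lock ratio, summed c_D over summed c_J for the last three Sunday readings, 1.27; single readings ran from 1.20 to 1.37.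

The rule has borders. At 0.667 h Sunday's ratio read 2.77, about twice the lock ratio, and at 2.00 h it read 1.36, so in Sunday's readings the rule holds from about then. For noon I could not carry it past the change to 30 °C at 6.0 h, a temperature no earlier run shows. I expected spring to end near the lock ratio, though a ratio gives no J until c_D is read.

The forecast said spring, with J at 1 % (0 % to 8 %) for noon and 12 % (8 % to 16 %) for spring, having seen “D and J decline together with a nearly constant D/J ratio”.

The flasks gave spring: J ended at 1.94 % in noon and 17.4 % in spring, 5.4 percentage points above the forecast.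

    D ⇌ J (K = 0.790, k = 0.00983 min⁻¹, Ea = 72.0 kJ mol⁻¹, ΔH = −11.0 kJ mol⁻¹)
    J ⇌ E (K = 2.00, k = 0.00178 min⁻¹, Ea = 84.0 kJ mol⁻¹, ΔH = −14.0 kJ mol⁻¹)
    E ⇌ D (k = 0.00112 min⁻¹, Ea = 80.0 kJ mol⁻¹)
    2 D → L (k = 0.00498 M⁻¹ min⁻¹, Ea = 65.0 kJ mol⁻¹)
    D ⇌ X (K = 1.70, k = 1.68 × 10⁻⁴ min⁻¹, Ea = 100 kJ mol⁻¹, ΔH = −13.0 kJ mol⁻¹)
    (constants at −10 °C)

Spring ended with c_D at 22 % beside that 17.4 % of J, a ratio of 1.24 against the lock ratio of 1.27. Noon, past its border, ended at a ratio of 2.46, about twice the lock ratio. The neighbouring flask was noon read at 5.0 h instead, still at −10 °C. Its c_D of 33.2 % divided by the lock ratio reckons J at 26.1 %. The flask read 26.8 %.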